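**Plan**
- Retrosynthetic cuts: the four O–Si bonds (last step); then O1–C2 of ring C together with the C3–H bond; then C4–C3 (ring A aldehyde plus ring B 1-arylvinyl anion); ring B at aryl–geranyl and aryl–acetyl; ring A at C–CHO and C–OH.
- Enabling feature: C2 is an unsubstituted CH2 on O1, and C3 is the enolisable alpha-carbon of the C4 ketone that carries ring B. Ring C is therefore the adduct of the ring A phenol oxygen to a 2-aryl-propenoyl unit (C4=O, C3=C2H2), and its only stereocentre can be written last, by protonation.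
- Forward order: ring A aldehyde 5 (3 steps from 2-methylresorcinol) and ring B methyl ketone 13 (3 steps from 4,6-dibromoresorcinol) are joined by a Shapiro reaction; oxidation gives hydroxy enone 18; ring C is closed last; the silyl groups are then removed.
- Stereochemistry: C3 (R) arises during ring closure by catalyst-controlled protonation of the enolate; the E-alkene comes unchanged from geranyl bromide.
- Ring A regiochemistry (6-methyl): phenol 4 is symmetric, so formylation can give only one aldehyde, in which the free OH is O1 and the silyloxy group beside the methyl is O5.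
- TIPS ethers throughout: stable to the organolithium steps at low temperature and removed by buffered fluoride, without acid (geranyl chain) or base (C3).

Key step: step 10

Remark: C3 of the target is (R) (CIP order C4 > C2 > C1′ > H), unchanged in the silylated precursor 20; 1, 6 and 8 are taken as commercial.

**Route**

Step 1
Reactants: 1 2-methylresorcinol
Product: 2 2-methyl-1,3-bis(triisopropylsilyloxy)benzene
Conditions: TIPSCl (2.4 equiv), imidazole, DMF, 40 °C
Reagents that add atoms: chlorotriisopropylsilane (TIPSCl), CC(C)[Si](Cl)(C(C)C)C(C)C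
Why: Imidazole-mediated silylation of phenols should protect both hydroxyls as TIPS ethers, which survive the later low-temperature organometallic steps.

Step 2
Reactants: 2 2-methyl-1,3-bis(triisopropylsilyloxy)benzene
Product: 4 4-methyl-3,5-bis(triisopropylsilyloxy)phenol, via arylboronate 3 (not isolated)
Conditions: B2pin2, [Ir(OMe)(cod)]2 (1.5 mol %), dtbpy (3 mol %), THF, 80 °C; then KHSO5 (as the triple salt 2KHSO5·KHSO4·K2SO4), acetone/H2O, 0 °C to rt
Reagents that add atoms: bis(pinacolato)diboron, CC1(C)OB(OC1(C)C)B1OC(C)(C)C(C)(C)O1 (boron of 3); potassium peroxymonosulfate, [K+].[O-]S(=O)(=O)OO (oxygen of 4)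
Why: Sterically governed iridium-catalysed C–H borylation (Hartwig–Miyaura type) should take the only ring C–H without an ortho substituent, para to the methyl group, and one-pot oxidation of the C–B bond should give the phenol.

Step 3
Reactants: 4 4-methyl-3,5-bis(triisopropylsilyloxy)phenol
Product: 5 2-hydroxy-5-methyl-4,6-bis(triisopropylsilyloxy)benzaldehyde
Conditions: MgCl2, Et3N, (CH2O)n, MeCN, reflux; cold 1 M HCl work-up
Reagents that add atoms: paraformaldehyde (formaldehyde), C=O
Why: Magnesium-phenoxide-directed ortho-formylation (Casnati–Skattebøl) should give a single aldehyde, because the two ortho positions of 4 are equivalent by symmetry and the para position carries the methyl group.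

Step 4
Reactants: 6 4,6-dibromoresorcinol
Product: 7 1,5-dibromo-2,4-bis(triisopropylsilyloxy)benzene
Conditions: TIPSCl (2.4 equiv), imidazole, DMF, rt to 40 °C
Reagents that add atoms: chlorotriisopropylsilane (TIPSCl), CC(C)[Si](Cl)(C(C)C)C(C)C
Why: The same phenol silylation as in step 1 should give the symmetric bis-TIPS ether.

Step 5
Reactants: 7 1,5-dibromo-2,4-bis(triisopropylsilyloxy)benzene; 8 geranyl bromide [(2E)-1-bromo-3,7-dimethylocta-2,6-diene]
Product: 11 1-bromo-5-[(2E)-3,7-dimethylocta-2,6-dien-1-yl]-2,4-bis(triisopropylsilyloxy)benzene, via aryllithium 9 (not isolated), via arylcopper 10 (not isolated)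
Conditions: n-BuLi (1.0 equiv), THF, –78 °C; CuBr·SMe2 (1.0 equiv), –78 to –40 °C; 8, –40 to 0 °C
Reagents that add atoms: n-butyllithium, [Li]CCCC (lithium of 9); CuBr·SMe2, Br[Cu].CSC (copper of 10)
Why: Single bromine–lithium exchange on the symmetric dibromide, transmetalation to copper and SN2 allylation at the primary carbon of geranyl bromide should install the geranyl group with the E-alkene intact and leave the second bromide for step 6.

Step 6
Reactants: 11 1-bromo-5-[(2E)-3,7-dimethylocta-2,6-dien-1-yl]-2,4-bis(triisopropylsilyloxy)benzene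
Product: 13 1-{5-[(2E)-3,7-dimethylocta-2,6-dien-1-yl]-2,4-bis(triisopropylsilyloxy)phenyl}ethanone, via aryllithium 12 (not isolated)
Conditions: n-BuLi (1.05 equiv), THF, –78 °C; MeC(O)N(OMe)Me, –78 to 0 °C; H2O
Reagents that add atoms: n-butyllithium, [Li]CCCC (lithium of 12); N-methoxy-N-methylacetamide, CC(=O)N(C)OC
Why: Bromine–lithium exchange followed by Weinreb ketone synthesis should give the methyl ketone without over-addition, because the chelated tetrahedral adduct persists until work-up.

Step 7
Reactants: 13 1-{5-[(2E)-3,7-dimethylocta-2,6-dien-1-yl]-2,4-bis(triisopropylsilyloxy)phenyl}ethanone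
Product: 14 (E)-2,4,6-triisopropylbenzenesulfonylhydrazone of ketone 13
Conditions: 2,4,6-triisopropylbenzenesulfonyl hydrazide, cat. HCl, THF/MeCN, rt
Reagents that add atoms: 2,4,6-triisopropylbenzenesulfonyl hydrazide, CC(C)c1cc(C(C)C)c(S(=O)(=O)NN)c(C(C)C)c1
Why: Acid-catalysed hydrazone formation should give the E-hydrazone, whose N–N bond lies syn to the methyl group as the directed deprotonation of step 8 requires.

Step 8
Reactants: 14 (E)-2,4,6-triisopropylbenzenesulfonylhydrazone of ketone 13; 5 2-hydroxy-5-methyl-4,6-bis(triisopropylsilyloxy)benzaldehyde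
Product: 17 racemic 2-{1-hydroxy-2-[5-((2E)-3,7-dimethylocta-2,6-dien-1-yl)-2,4-bis(triisopropylsilyloxy)phenyl]prop-2-en-1-yl}-4-methyl-3,5-bis(triisopropylsilyloxy)phenol, via vinyllithium 15 (not isolated), via sodium phenoxide 16 (not isolated)
Conditions: 14, n-BuLi (2.1 equiv), THF, –78 °C then 0 °C until N2 evolution ends, recool to –78 °C; 16 (from 5, NaH, THF, 0 °C) added at –78 °C, then to –40 °C; cold H2O quench, neutral work-up
Reagents that add atoms: n-butyllithium, [Li]CCCC (lithium of 15); sodium hydride, [Na+].[H-] (sodium of 16)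
Why: The Shapiro reaction should convert 14 by double deprotonation and loss of sulfinate and N2 into the 1-arylvinyllithium 15, which adds to the aldehyde of the pre-formed phenoxide 16 and so forms the C3–C4 bond; the carbinol centre is racemic and is removed in step 9.

Step 9
Reactants: 17 racemic allylic benzylic alcohol from step 8
Product: 18 2-{5-[(2E)-3,7-dimethylocta-2,6-dien-1-yl]-2,4-bis(triisopropylsilyloxy)phenyl}-1-[2-hydroxy-5-methyl-4,6-bis(triisopropylsilyloxy)phenyl]prop-2-en-1-one
Conditions: activated MnO2 (excess), CH2Cl2, 0 °C to rt; filtration, rapid chromatography on neutral silica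
Reagents that add atoms: none
Why: MnO2 oxidation of an alcohol that is both allylic and benzylic should give the enone under neutral, base-free conditions, in which the hydrogen-bonded phenol O1–H is expected not to add to the new acceptor.

Step 10
Reactants: 18 hydroxy enone from step 9
Product: 20 (3R)-3-{5-[(2E)-3,7-dimethylocta-2,6-dien-1-yl]-2,4-bis(triisopropylsilyloxy)phenyl}-6-methyl-5,7-bis(triisopropylsilyloxy)chroman-4-one, via ring C enolate 19 (not isolated)
Conditions: squaramide of 9-amino-9-deoxy-epi-quinidine or -epi-quinine and 3,5-bis(trifluoromethyl)aniline (10 mol %; pseudoenantiomer chosen for the configuration of 20), toluene, –30 °C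
Reagents that add atoms: none
Why: Proposed new method: the quinuclidine nitrogen of the bifunctional catalyst takes the proton of the only free phenol (O1–H) while the squaramide N–H pair binds the C4 carbonyl; O1 then adds to the unsubstituted alkene terminus C2, ring C closes in the 6-endo-trig mode to give enolate 19 as a hydrogen-bonded ion pair with the chiral quinuclidinium, and the N–H proton of that ion is finally passed to C3. The closest known reaction types are the cinchona-thiourea- or squaramide-catalysed intramolecular oxa-Michael addition of 2-hydroxyaryl enones to chromanones and the organocatalytic conjugate addition/enantioselective protonation of alpha-substituted acrylic acceptors; their union on an alpha-aryl vinyl ketone, where C2 stays achiral and the stereocentre is born only in the proton transfer, is the new element. C3 is therefore controlled by the catalyst alone, through face-selective protonation of 19 inside the ion pair; a first trial shows which pseudoenantiomer, quinidine- or quinine-derived, delivers the (R) product. Site selectivity for the 6-methyl (not 8-methyl) chromanone needs no control in the step itself, because O5 and both ring B oxygens are silylated and O1–H is the only nucleophile. Enantioselectivity further requires that catalysed closure outruns uncatalysed closure and that protonation outruns epimerisation of 20, which the non-polar solvent, the low temperature, the weak tertiary-amine base and the loss of the phenol anchor in the product should secure. The enolate geometry is fixed by ring C, so only one enolate isomer has to be discriminated.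

Step 11
Reactants: 20 (3R)-tetrakis(triisopropylsilyl) isoflavanone from step 10
Product: 21 (3R)-3-{2,4-dihydroxy-5-[(2E)-3,7-dimethylocta-2,6-dien-1-yl]phenyl}-5,7-dihydroxy-6-methylchroman-4-one (CNP0348256.1)
Conditions: TBAF/AcOH (1:1, 6 equiv), THF, 0 °C
Reagents that add atoms: none
Why: Fluoride cleavage of aryl silyl ethers, buffered with acetic acid so that no free phenoxide or strong acid is present, should release the four phenols without epimerising C3 or cyclising the geranyl chain onto the neighbouring hydroxyl.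

**Compound list**

1 | 2-methylresorcinol (2-methylbenzene-1,3-diol) | Cc1c(O)cccc1O | starting material
2 | 2-methyl-1,3-bis(triisopropylsilyloxy)benzene | Cc1c(O[Si](C(C)C)(C(C)C)C(C)C)cccc1O[Si](C(C)C)(C(C)C)C(C)C | intermediate
3 | 2-[4-methyl-3,5-bis(triisopropylsilyloxy)phenyl]-4,4,5,5-tetramethyl-1,3,2-dioxaborolane (not isolated) | Cc1c(O[Si](C(C)C)(C(C)C)C(C)C)cc(B2OC(C)(C)C(C)(C)O2)cc1O[Si](C(C)C)(C(C)C)C(C)C | intermediate
4 | 4-methyl-3,5-bis(triisopropylsilyloxy)phenol | Cc1c(O[Si](C(C)C)(C(C)C)C(C)C)cc(O)cc1O[Si](C(C)C)(C(C)C)C(C)C | intermediate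
5 | 2-hydroxy-5-methyl-4,6-bis(triisopropylsilyloxy)benzaldehyde | O=Cc1c(O)cc(O[Si](C(C)C)(C(C)C)C(C)C)c(C)c1O[Si](C(C)C)(C(C)C)C(C)C | intermediate
6 | 4,6-dibromoresorcinol (4,6-dibromobenzene-1,3-diol) | Oc1cc(O)c(Br)cc1Br | starting material
7 | 1,5-dibromo-2,4-bis(triisopropylsilyloxy)benzene | Brc1cc(Br)c(O[Si](C(C)C)(C(C)C)C(C)C)cc1O[Si](C(C)C)(C(C)C)C(C)C | intermediate
8 | geranyl bromide, (2E)-1-bromo-3,7-dimethylocta-2,6-diene | CC(C)=CCC/C(C)=C/CBr | starting material
9 | [5-bromo-2,4-bis(triisopropylsilyloxy)phenyl]lithium (not isolated) | [Li]c1cc(Br)c(O[Si](C(C)C)(C(C)C)C(C)C)cc1O[Si](C(C)C)(C(C)C)C(C)C | intermediate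
10 | [5-bromo-2,4-bis(triisopropylsilyloxy)phenyl]copper (not isolated) | [Cu]c1cc(Br)c(O[Si](C(C)C)(C(C)C)C(C)C)cc1O[Si](C(C)C)(C(C)C)C(C)C | intermediate
11 | 1-bromo-5-[(2E)-3,7-dimethylocta-2,6-dien-1-yl]-2,4-bis(triisopropylsilyloxy)benzene | CC(C)=CCC/C(C)=C/Cc1cc(Br)c(O[Si](C(C)C)(C(C)C)C(C)C)cc1O[Si](C(C)C)(C(C)C)C(C)C | intermediate
12 | {5-[(2E)-3,7-dimethylocta-2,6-dien-1-yl]-2,4-bis(triisopropylsilyloxy)phenyl}lithium (not isolated) | CC(C)=CCC/C(C)=C/Cc1cc([Li])c(O[Si](C(C)C)(C(C)C)C(C)C)cc1O[Si](C(C)C)(C(C)C)C(C)C | intermediate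
13 | 1-{5-[(2E)-3,7-dimethylocta-2,6-dien-1-yl]-2,4-bis(triisopropylsilyloxy)phenyl}ethanone | CC(C)=CCC/C(C)=C/Cc1cc(C(C)=O)c(O[Si](C(C)C)(C(C)C)C(C)C)cc1O[Si](C(C)C)(C(C)C)C(C)C | intermediate
14 | (E)-2,4,6-triisopropylbenzenesulfonylhydrazone of 13 | CC(C)=CCC/C(C)=C/Cc1cc(/C(C)=N/NS(=O)(=O)c2c(C(C)C)cc(C(C)C)cc2C(C)C)c(O[Si](C(C)C)(C(C)C)C(C)C)cc1O[Si](C(C)C)(C(C)C)C(C)C | intermediate
15 | 1-{5-[(2E)-3,7-dimethylocta-2,6-dien-1-yl]-2,4-bis(triisopropylsilyloxy)phenyl}vinyllithium (not isolated) | CC(C)=CCC/C(C)=C/Cc1cc(C([Li])=C)c(O[Si](C(C)C)(C(C)C)C(C)C)cc1O[Si](C(C)C)(C(C)C)C(C)C | intermediate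
16 | sodium 2-formyl-4-methyl-3,5-bis(triisopropylsilyloxy)phenoxide (not isolated) | [Na+].O=Cc1c([O-])cc(O[Si](C(C)C)(C(C)C)C(C)C)c(C)c1O[Si](C(C)C)(C(C)C)C(C)C | intermediate
17 | racemic 2-{1-hydroxy-2-[5-((2E)-3,7-dimethylocta-2,6-dien-1-yl)-2,4-bis(triisopropylsilyloxy)phenyl]prop-2-en-1-yl}-4-methyl-3,5-bis(triisopropylsilyloxy)phenol | CC(C)=CCC/C(C)=C/Cc1cc(C(=C)C(O)c2c(O)cc(O[Si](C(C)C)(C(C)C)C(C)C)c(C)c2O[Si](C(C)C)(C(C)C)C(C)C)c(O[Si](C(C)C)(C(C)C)C(C)C)cc1O[Si](C(C)C)(C(C)C)C(C)C | intermediate
18 | 2-{5-[(2E)-3,7-dimethylocta-2,6-dien-1-yl]-2,4-bis(triisopropylsilyloxy)phenyl}-1-[2-hydroxy-5-methyl-4,6-bis(triisopropylsilyloxy)phenyl]prop-2-en-1-one | CC(C)=CCC/C(C)=C/Cc1cc(C(=C)C(=O)c2c(O)cc(O[Si](C(C)C)(C(C)C)C(C)C)c(C)c2O[Si](C(C)C)(C(C)C)C(C)C)c(O[Si](C(C)C)(C(C)C)C(C)C)cc1O[Si](C(C)C)(C(C)C)C(C)C | intermediate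
19 | ring C enolate of 20, held as ion pair with the protonated catalyst and drawn as the neutral enol, 3-aryl-6-methyl-5,7-bis(triisopropylsilyloxy)-2H-chromen-4-ol (not isolated) | CC(C)=CCC/C(C)=C/Cc1cc(C2=C(O)c3c(O[Si](C(C)C)(C(C)C)C(C)C)c(C)c(O[Si](C(C)C)(C(C)C)C(C)C)cc3OC2)c(O[Si](C(C)C)(C(C)C)C(C)C)cc1O[Si](C(C)C)(C(C)C)C(C)C | intermediate
20 | (3R)-3-{5-[(2E)-3,7-dimethylocta-2,6-dien-1-yl]-2,4-bis(triisopropylsilyloxy)phenyl}-6-methyl-5,7-bis(triisopropylsilyloxy)chroman-4-one | CC(C)=CCC/C(C)=C/Cc1cc([C@@H]2COc3cc(O[Si](C(C)C)(C(C)C)C(C)C)c(C)c(O[Si](C(C)C)(C(C)C)C(C)C)c3C2=O)c(O[Si](C(C)C)(C(C)C)C(C)C)cc1O[Si](C(C)C)(C(C)C)C(C)C | intermediate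
21 | (3R)-3-{2,4-dihydroxy-5-[(2E)-3,7-dimethylocta-2,6-dien-1-yl]phenyl}-5,7-dihydroxy-6-methylchroman-4-one (CNP0348256.1) | CC(C)=CCC/C(C)=C/Cc1cc([C@@H]2COc3cc(O)c(C)c(O)c3C2=O)c(O)cc1O | target

**Summary**

Total step count: 11. Longest linear sequence: 8 steps (steps 4, 5, 6, 7, 8, 9, 10, 11).

Steps most likely to fail:

1. Step 10 (proposed new method). The risk is low enantioselectivity, through uncatalysed background ring closure or through epimerisation of the product by the amine catalyst. Fallback, known chemistry: setting out from 18, catalytic Et3N in CH2Cl2 at rt should close ring C without stereocontrol to the racemic tetrakis(triisopropylsilyl) isoflavanone F1. Asymmetric transfer hydrogenation of F1 under dynamic kinetic resolution (RuCl[(R,R)-TsDPEN](p-cymene), HCO2H/Et3N, EtOAc, 40 °C) should then give the cis-(3R,4R)-isoflavan-4-ol F2, because C3 epimerises through the enol under the amine buffer while one enantiomer is reduced faster. Oxidation of F2 at C4 with Dess–Martin periodinane (NaHCO3, CH2Cl2, 0 °C) leaves C3 untouched and comes back to the route at 20.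

2. Step 8. The risks are migration of a triisopropylsilyl group to the vinyl carbanion or to the new alkoxide, and sluggish addition to a hindered, electron-rich aldehyde. Fallback: setting out from 13, KN(SiMe3)2 and PhNTf2 in THF at –78 °C should give the enol triflate F3. A Nozaki–Hiyama–Kishi coupling of F3 with aldehyde 5 (CrCl2, catalytic NiCl2, DMF, rt) then forms the same C3–C4 bond through a non-basic organochromium species and comes back to the route at 17.

3. Step 9. The risk is ring closure of the free phenol onto the new enone during oxidation or chromatography, which would give racemic material before the chiral catalyst is present. Fallback: setting out from 17, TESCl and imidazole in CH2Cl2 at –20 °C should silylate the phenol in preference to the hindered secondary alcohol and give the O1-triethylsilyl ether F4. Oxidation of F4 (Dess–Martin periodinane, NaHCO3, CH2Cl2) gives the O1-triethylsilyl enone F5, which can be purified and stored. HF·pyridine buffered with pyridine (THF, 0 °C) then cleaves only the aryl triethylsilyl ether ortho to the carbonyl group under acidic conditions and comes back to the route at 18, used at once in step 10.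

**Further compounds**

F1 | step 10 | racemic 3-{5-[(2E)-3,7-dimethylocta-2,6-dien-1-yl]-2,4-bis(triisopropylsilyloxy)phenyl}-6-methyl-5,7-bis(triisopropylsilyloxy)chroman-4-one | CC(C)=CCC/C(C)=C/Cc1cc(C2COc3cc(O[Si](C(C)C)(C(C)C)C(C)C)c(C)c(O[Si](C(C)C)(C(C)C)C(C)C)c3C2=O)c(O[Si](C(C)C)(C(C)C)C(C)C)cc1O[Si](C(C)C)(C(C)C)C(C)C
F2 | step 10 | (3R,4R)-3-{5-[(2E)-3,7-dimethylocta-2,6-dien-1-yl]-2,4-bis(triisopropylsilyloxy)phenyl}-6-methyl-5,7-bis(triisopropylsilyloxy)chroman-4-ol (3,4-cis) | CC(C)=CCC/C(C)=C/Cc1cc([C@@H]2COc3cc(O[Si](C(C)C)(C(C)C)C(C)C)c(C)c(O[Si](C(C)C)(C(C)C)C(C)C)c3[C@@H]2O)c(O[Si](C(C)C)(C(C)C)C(C)C)cc1O[Si](C(C)C)(C(C)C)C(C)C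
F3 | step 8 | 1-{5-[(2E)-3,7-dimethylocta-2,6-dien-1-yl]-2,4-bis(triisopropylsilyloxy)phenyl}vinyl trifluoromethanesulfonate | CC(C)=CCC/C(C)=C/Cc1cc(C(=C)OS(=O)(=O)C(F)(F)F)c(O[Si](C(C)C)(C(C)C)C(C)C)cc1O[Si](C(C)C)(C(C)C)C(C)C
F4 | step 9 | racemic O1-triethylsilyl ether of 17 | CC(C)=CCC/C(C)=C/Cc1cc(C(=C)C(O)c2c(O[Si](CC)(CC)CC)cc(O[Si](C(C)C)(C(C)C)C(C)C)c(C)c2O[Si](C(C)C)(C(C)C)C(C)C)c(O[Si](C(C)C)(C(C)C)C(C)C)cc1O[Si](C(C)C)(C(C)C)C(C)C
F5 | step 9 | O1-triethylsilyl ether of enone 18 | CC(C)=CCC/C(C)=C/Cc1cc(C(=C)C(=O)c2c(O[Si](CC)(CC)CC)cc(O[Si](C(C)C)(C(C)C)C(C)C)c(C)c2O[Si](C(C)C)(C(C)C)C(C)C)c(O[Si](C(C)C)(C(C)C)C(C)C)cc1O[Si](C(C)C)(C(C)C)C(C)C
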